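**Plan**

1. Rings: ring A is the 3-hydroxy-5-alkylphenyl ring, ring B the 3,5-dihydroxy-4-aryloxyphenyl ring that bears the carbinol. Enabling feature: in the 22-membered ring the E-CH=CH unit is followed, on the carbinol side, by a CH2–CH2 bond; with a carboxyl group placed on the second CH2, the array CH=CH–CH2–CH(CO2H) is the retron of an Ireland–Claisen rearrangement. Because its two ends are already joined through ring A, the ether oxygen and ring B, the allyl ester precursor can be a 22-membered macrolactone with an exocyclic vinyl group.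
2. Retrosynthetic cuts, in order: O-protecting groups; C–CO2H (helper carboxyl); the allylic CH2–CH2 bond ([3,3] shift, lactone to carbocycle of the same ring size); lactone C–O; vinyl–carbinol C–C; ring A aryl–CH2; benzylic C–C at ring B; diaryl ether C–O.
3. Forward: ring B phenol and ring A boronic acid → diaryl ether → carbinol side chain on ring B → side chain on ring A → macrolactone (temporary ring, ester tether) → Ireland–Claisen rearrangement (C–C bond, carbocycle and E-alkene in one event) → radical decarboxylation → deprotection.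
4. Stereochemistry: the (R)-carbinol comes from a catalyst-controlled dialkylzinc addition to the ring B aldehyde and is then only carried along; the E-alkene comes from the chair transition state of the sigmatropic shift; two transient stereocentres are erased.

Key step: step 14

Remark: the carbinol carbon made in step 11 and the carboxyl-bearing carbon made in step 14 are carried as mixtures of both configurations, because both are erased (steps 14 and 15); compounds 1, 5, 11 and 15 are taken as commercially available.

**Route**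

Step 1
Reactants: 1 3,4,5-trihydroxybenzaldehyde
Product: 2 3,5-dihydroxy-4-(prop-2-en-1-yloxy)benzaldehyde
Conditions: allyl bromide (1.0 equiv), KHCO3, DMF, Ar, rt
Reagents that add atoms: allyl bromide, C=CCBr
Why: Williamson ether synthesis under weak-base control, in which only the 4-OH (para to the formyl group and therefore the most acidic phenol) should be deprotonated by hydrogencarbonate and alkylated.

Step 2
Reactants: 2 3,5-dihydroxy-4-(prop-2-en-1-yloxy)benzaldehyde
Product: 3 3,5-bis(methoxymethoxy)-4-(prop-2-en-1-yloxy)benzaldehyde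
Conditions: MOMCl, iPr2NEt, CH2Cl2, 0 °C → rt
Reagents that add atoms: chloromethyl methyl ether, COCCl
Why: O-alkylation of the two remaining phenols with an α-chloro ether (MOM acetal formation), to which the aldehyde and the allyl ether are inert.

Step 3
Reactants: 3 3,5-bis(methoxymethoxy)-4-(prop-2-en-1-yloxy)benzaldehyde
Product: 4 4-hydroxy-3,5-bis(methoxymethoxy)benzaldehyde
Conditions: Pd(PPh3)4 (2 mol %), K2CO3, MeOH, rt
Reagents that add atoms: none
Why: Tsuji–Trost-type deallylation in which zerovalent palladium ionises the aryl allyl ether (the para-formyl phenoxide is a good leaving group) and methanol takes up the allyl fragment, K2CO3 acting only as proton shuttle while acetals and aldehyde stay intact.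

Step 4
Reactants: 5 3,5-dibromophenol
Product: 6 1,3-dibromo-5-(methoxymethoxy)benzene
Conditions: MOMCl, iPr2NEt, CH2Cl2, 0 °C → rt
Reagents that add atoms: chloromethyl methyl ether, COCCl
Why: MOM acetal formation by O-alkylation of the phenol, giving a protecting group that survives organolithium, cross-coupling and enolate chemistry.

Step 5
Reactants: 6 1,3-dibromo-5-(methoxymethoxy)benzene
Product: 9 [3-bromo-5-(methoxymethoxy)phenyl]boronic acid, via aryllithium 7 (not isolated), via lithium aryltriisopropoxyborate 8 (not isolated)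
Conditions: B(OiPr)3, n-BuLi (1.0 equiv, slow addition), toluene/THF, −78 °C; then aq. HCl to pH 5, 0 °C
Reagents that add atoms: triisopropyl borate, CC(C)OB(OC(C)C)OC(C)C; water, O
Why: Bromine–lithium exchange at one of the two equivalent C–Br bonds with in-situ borylation (the ate complex 8 protects the ring from a second exchange, and exchange outruns MOM-directed ortho-lithiation at −78 °C), followed by hydrolysis of the borate.

Step 6
Reactants: 4 4-hydroxy-3,5-bis(methoxymethoxy)benzaldehyde; 9 [3-bromo-5-(methoxymethoxy)phenyl]boronic acid (2 equiv)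
Product: 10 4-[3-bromo-5-(methoxymethoxy)phenoxy]-3,5-bis(methoxymethoxy)benzaldehyde
Conditions: Cu(OAc)2 (1.0 equiv), pyridine (5 equiv), 4 Å molecular sieves, CH2Cl2, air, rt
Reagents that add atoms: none
Why: Chan–Lam oxidative C–O coupling (copper phenoxide, transmetalation with the arylboronic acid, reductive elimination), which runs at room temperature, is known for 2,6-disubstituted and electron-poor phenols, and leaves the aryl bromide, the aldehyde and the MOM acetals untouched.

Step 7
Reactants: 10 4-[3-bromo-5-(methoxymethoxy)phenoxy]-3,5-bis(methoxymethoxy)benzaldehyde; 11 ethyl 6-iodohexanoate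
Product: 13 ethyl (7R)-7-{4-[3-bromo-5-(methoxymethoxy)phenoxy]-3,5-bis(methoxymethoxy)phenyl}-7-hydroxyheptanoate, via bis(6-ethoxy-6-oxohexyl)zinc 12 (not isolated)
Conditions: 11, Et2Zn (neat), CuI (cat.), 50 °C, then vacuum; Ti(OiPr)4 (2 equiv), (1S,2S)-1,2-bis(trifluoromethanesulfonamido)cyclohexane (8 mol %), toluene, −20 °C; then 10
Reagents that add atoms: none
Why: Iodine–zinc exchange gives the ester-bearing dialkylzinc 12, and its titanium–bis(sulfonamide)-catalysed asymmetric 1,2-addition to the aromatic aldehyde should place the alkyl group on the Re face (the (1S,2S)-ligand is the mirror image of the one known to give (S)-carbinols from aromatic aldehydes), so that the (R)-carbinol forms while ester and aryl bromide are inert to the dialkylzinc.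

Step 8
Reactants: 13 ethyl (7R)-7-{4-[3-bromo-5-(methoxymethoxy)phenoxy]-3,5-bis(methoxymethoxy)phenyl}-7-hydroxyheptanoate
Product: 14 ethyl (7R)-7-{4-[3-bromo-5-(methoxymethoxy)phenoxy]-3,5-bis(methoxymethoxy)phenyl}-7-[(tert-butyldimethylsilyl)oxy]heptanoate
Conditions: TBSCl, imidazole, DMF, rt
Reagents that add atoms: tert-butyldimethylsilyl chloride, CC(C)(C)[Si](C)(C)Cl
Why: Imidazole-promoted silyl ether formation masks the secondary benzylic alcohol for the oxidation and enolate steps without touching the stereocentre.

Step 9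
Reactants: 14 ethyl (7R)-7-{4-[3-bromo-5-(methoxymethoxy)phenoxy]-3,5-bis(methoxymethoxy)phenyl}-7-[(tert-butyldimethylsilyl)oxy]heptanoate; 15 hex-5-en-1-ol
Product: 17 ethyl (7R)-7-[(tert-butyldimethylsilyl)oxy]-7-{4-[3-(6-hydroxyhexyl)-5-(methoxymethoxy)phenoxy]-3,5-bis(methoxymethoxy)phenyl}heptanoate, via O-borylated alkylborane 16 (not isolated)
Conditions: 15, 9-BBN (2.1 equiv per 15), THF, 0 °C → rt; then 14, Pd(dppf)Cl2 (5 mol %), K3PO4 (3 M aq.), DMF, 60 °C
Reagents that add atoms: none
Why: Anti-Markovnikov hydroboration of the terminal alkene (the hydroxyl is tied up as its borinate) and B-alkyl Suzuki–Miyaura coupling with the aryl bromide join the six-carbon chain to ring A, and the phosphate base at 60 °C should spare the ethyl ester, the silyl ether and the acetals.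

Step 10
Reactants: 17 ethyl (7R)-7-[(tert-butyldimethylsilyl)oxy]-7-{4-[3-(6-hydroxyhexyl)-5-(methoxymethoxy)phenoxy]-3,5-bis(methoxymethoxy)phenyl}heptanoate
Product: 18 ethyl (7R)-7-[(tert-butyldimethylsilyl)oxy]-7-{3,5-bis(methoxymethoxy)-4-[3-(methoxymethoxy)-5-(6-oxohexyl)phenoxy]phenyl}heptanoate
Conditions: Dess–Martin periodinane, pyridine, CH2Cl2, 0 °C → rt
Reagents that add atoms: none
Why: Dess–Martin oxidation of the primary alcohol to the aldehyde under buffered, non-acidic conditions compatible with silyl ether, acetals and ester.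

Step 11
Reactants: 18 ethyl (7R)-7-[(tert-butyldimethylsilyl)oxy]-7-{3,5-bis(methoxymethoxy)-4-[3-(methoxymethoxy)-5-(6-oxohexyl)phenoxy]phenyl}heptanoate
Product: 19 ethyl (7R)-7-[(tert-butyldimethylsilyl)oxy]-7-{4-[3-(6-hydroxyoct-7-en-1-yl)-5-(methoxymethoxy)phenoxy]-3,5-bis(methoxymethoxy)phenyl}heptanoate (both configurations at the allylic carbinol carbon)
Conditions: CH2=CHMgBr (1.2 equiv), THF, −78 °C
Reagents that add atoms: vinylmagnesium bromide, C=C[Mg]Br
Why: Grignard 1,2-addition to the aldehyde, which at −78 °C is far more electrophilic than the ethyl ester; the new carbinol centre forms without control, which is immaterial because it becomes an alkene carbon in step 14.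

Step 12
Reactants: 19 ethyl (7R)-7-[(tert-butyldimethylsilyl)oxy]-7-{4-[3-(6-hydroxyoct-7-en-1-yl)-5-(methoxymethoxy)phenoxy]-3,5-bis(methoxymethoxy)phenyl}heptanoate
Product: 20 (7R)-7-[(tert-butyldimethylsilyl)oxy]-7-{4-[3-(6-hydroxyoct-7-en-1-yl)-5-(methoxymethoxy)phenoxy]-3,5-bis(methoxymethoxy)phenyl}heptanoic acid
Conditions: LiOH, THF/MeOH/H2O, rt; then aq. HCl to pH 4, 0 °C
Reagents that add atoms: lithium hydroxide, [Li+].[OH-]
Why: Saponification (acyl substitution by hydroxide) of the unhindered ethyl ester, with silyl ether, acetals and allylic alcohol stable to aqueous base.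

Step 13
Reactants: 20 (7R)-7-[(tert-butyldimethylsilyl)oxy]-7-{4-[3-(6-hydroxyoct-7-en-1-yl)-5-(methoxymethoxy)phenoxy]-3,5-bis(methoxymethoxy)phenyl}heptanoic acid
Product: 22 22-membered macrolactone of seco acid 20 (ester between its carboxyl group and its allylic hydroxyl; exocyclic vinyl group; R at the silyloxy carbon), via mixed anhydride 21 (not isolated)
Conditions: 2-methyl-6-nitrobenzoic anhydride (1.3 equiv), DMAP (6 equiv), CH2Cl2, rt, slow addition of 20 (final 2 mM)
Reagents that add atoms: none
Why: Shiina macrolactonisation, in which mixed anhydride 21 is activated by DMAP and trapped intramolecularly by the secondary allylic hydroxyl under high dilution, closes the 22-membered lactone at room temperature without touching the stereocentre or the protecting groups.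

Step 14
Reactants: 22 22-membered macrolactone with exocyclic vinyl group
Product: 25 macrocyclic carboxylic acid (22-membered carbocycle; E-alkene; carboxyl group on the ring carbon next to the allylic CH2 on the carbinol side; R at the silyloxy carbon), via silyl ketene acetal 23 (not isolated), via trimethylsilyl ester 24 (not isolated)
Conditions: Me3SiCl/Et3N, THF, −78 °C; LiN(iPr)2; −78 °C → rt, then 60 °C; aq. NaH2PO4 work-up
Reagents that add atoms: none
Why: Deprotonation of the lactone α-CH2 and O-silylation give ketene acetal 23, in which the O–C(OSiMe3)=CH unit and the exocyclic vinyl group form an allyl vinyl ether; on warming, a concerted suprafacial [3,3]-sigmatropic shift makes the bond between the α-carbon and the vinyl CH2 and breaks the lactone C–O bond, giving silyl ester 24 and, after hydrolysis, acid 25. The closest known reaction type is the Ireland–Claisen rearrangement of lactones that carry an alkenyl group on the carbinol carbon (lactone-to-carbocycle ring transposition). The 22-membered carbocycle is closed through a six-membered chair transition state embedded in the 22-membered lactone, so this is a ring-size-conserving transposition inside an existing ring and not an exo or endo closure of an open chain, and no high dilution is needed. No permanent stereocentre is formed: the carboxyl-bearing carbon arises as a mixture and is erased in step 15, while the E-geometry of the new alkene is set by the chair transition state with the chain leading to ring A pseudo-equatorial on the carbinol carbon. The selectivity needed is enolisation at the lactone α-position only and E over Z; the first is secured because MOM acetals, silyl ether and diaryl ether offer no C–H of comparable acidity toward LiN(iPr)2 at −78 °C and in-situ Me3SiCl trapping prevents Claisen condensation or ketene loss, the second by the pseudo-equatorial preference in an unstrained large ring. The (R)-silyloxy stereocentre lies five bonds from the reacting array and is not involved.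

Step 15
Reactants: 25 macrocyclic carboxylic acid
Product: 27 O-tert-butyldimethylsilyl tris-O-(methoxymethyl) derivative of the target, via thiohydroxamate ester 26 (not isolated)
Conditions: 1-hydroxypyridine-2(1H)-thione, DCC, DMAP (cat.), CH2Cl2, rt, dark; then Bu3SnH, hν (tungsten lamp), PhH, rt
Reagents that add atoms: none
Why: Barton reductive decarboxylation, in which the thiohydroxamate ester fragments under visible light to CO2 and a secondary alkyl radical that abstracts hydrogen from Bu3SnH, removes the helper carboxyl group and its stereocentre while the isolated E-alkene, silyl ether and acetals are inert to the tin-radical chain.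

Step 16
Reactants: 27 O-tert-butyldimethylsilyl tris-O-(methoxymethyl) derivative of the target
Product: 28 target
Conditions: HCl (2 M in MeOH), MeOH/THF, 0 °C → rt
Reagents that add atoms: none
Why: Acid-catalysed methanolysis (transacetalisation of the three aryl MOM ethers and solvolysis of the silyl ether) in one operation, during which the benzylic carbinol should not ionise because ring B offers only meta oxygen substituents and a twisted para-aryloxy group, so that the (R)-configuration and the E-alkene are retained.

**Compound list**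

1 | 3,4,5-trihydroxybenzaldehyde | O=Cc1cc(O)c(O)c(O)c1 | starting material
2 | 3,5-dihydroxy-4-(prop-2-en-1-yloxy)benzaldehyde | O=Cc1cc(O)c(OCC=C)c(O)c1 | intermediate
3 | 3,5-bis(methoxymethoxy)-4-(prop-2-en-1-yloxy)benzaldehyde | O=Cc1cc(OCOC)c(OCC=C)c(OCOC)c1 | intermediate
4 | 4-hydroxy-3,5-bis(methoxymethoxy)benzaldehyde | O=Cc1cc(OCOC)c(O)c(OCOC)c1 | intermediate
5 | 3,5-dibromophenol | Oc1cc(Br)cc(Br)c1 | starting material
6 | 1,3-dibromo-5-(methoxymethoxy)benzene | COCOc1cc(Br)cc(Br)c1 | intermediate
7 | [3-bromo-5-(methoxymethoxy)phenyl]lithium | [Li]c1cc(Br)cc(OCOC)c1 | intermediate (not isolated)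
8 | lithium [3-bromo-5-(methoxymethoxy)phenyl]tri(propan-2-yloxy)borate | [Li+].CC(C)O[B-](OC(C)C)(OC(C)C)c1cc(Br)cc(OCOC)c1 | intermediate (not isolated)
9 | [3-bromo-5-(methoxymethoxy)phenyl]boronic acid | OB(O)c1cc(Br)cc(OCOC)c1 | intermediate
10 | 4-[3-bromo-5-(methoxymethoxy)phenoxy]-3,5-bis(methoxymethoxy)benzaldehyde | O=Cc1cc(OCOC)c(Oc2cc(Br)cc(OCOC)c2)c(OCOC)c1 | intermediate
11 | ethyl 6-iodohexanoate | CCOC(=O)CCCCCI | starting material
12 | bis(6-ethoxy-6-oxohexyl)zinc | CCOC(=O)CCCCC[Zn]CCCCCC(=O)OCC | intermediate (not isolated)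
13 | ethyl (7R)-7-{4-[3-bromo-5-(methoxymethoxy)phenoxy]-3,5-bis(methoxymethoxy)phenyl}-7-hydroxyheptanoate | CCOC(=O)CCCCC[C@@H](O)c1cc(OCOC)c(Oc2cc(Br)cc(OCOC)c2)c(OCOC)c1 | intermediate
14 | ethyl (7R)-7-{4-[3-bromo-5-(methoxymethoxy)phenoxy]-3,5-bis(methoxymethoxy)phenyl}-7-[(tert-butyldimethylsilyl)oxy]heptanoate | CCOC(=O)CCCCC[C@@H](O[Si](C)(C)C(C)(C)C)c1cc(OCOC)c(Oc2cc(Br)cc(OCOC)c2)c(OCOC)c1 | intermediate
15 | hex-5-en-1-ol | OCCCCC=C | starting material
16 | 9-{6-[(9-borabicyclo[3.3.1]nonan-9-yl)oxy]hexyl}-9-borabicyclo[3.3.1]nonane | C1CCC2CCCC1B2CCCCCCOB1C2CCCC1CCC2 | intermediate (not isolated)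
17 | ethyl (7R)-7-[(tert-butyldimethylsilyl)oxy]-7-{4-[3-(6-hydroxyhexyl)-5-(methoxymethoxy)phenoxy]-3,5-bis(methoxymethoxy)phenyl}heptanoate | CCOC(=O)CCCCC[C@@H](O[Si](C)(C)C(C)(C)C)c1cc(OCOC)c(Oc2cc(CCCCCCO)cc(OCOC)c2)c(OCOC)c1 | intermediate
18 | ethyl (7R)-7-[(tert-butyldimethylsilyl)oxy]-7-{3,5-bis(methoxymethoxy)-4-[3-(methoxymethoxy)-5-(6-oxohexyl)phenoxy]phenyl}heptanoate | CCOC(=O)CCCCC[C@@H](O[Si](C)(C)C(C)(C)C)c1cc(OCOC)c(Oc2cc(CCCCCC=O)cc(OCOC)c2)c(OCOC)c1 | intermediate
19 | ethyl (7R)-7-[(tert-butyldimethylsilyl)oxy]-7-{4-[3-(6-hydroxyoct-7-en-1-yl)-5-(methoxymethoxy)phenoxy]-3,5-bis(methoxymethoxy)phenyl}heptanoate, both configurations at the allylic carbinol carbon | CCOC(=O)CCCCC[C@@H](O[Si](C)(C)C(C)(C)C)c1cc(OCOC)c(Oc2cc(CCCCCC(O)C=C)cc(OCOC)c2)c(OCOC)c1 | intermediate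
20 | (7R)-7-[(tert-butyldimethylsilyl)oxy]-7-{4-[3-(6-hydroxyoct-7-en-1-yl)-5-(methoxymethoxy)phenoxy]-3,5-bis(methoxymethoxy)phenyl}heptanoic acid, both configurations at the allylic carbinol carbon | OC(=O)CCCCC[C@@H](O[Si](C)(C)C(C)(C)C)c1cc(OCOC)c(Oc2cc(CCCCCC(O)C=C)cc(OCOC)c2)c(OCOC)c1 | intermediate
21 | mixed anhydride of 20 with 2-methyl-6-nitrobenzoic acid | Cc1cccc([N+](=O)[O-])c1C(=O)OC(=O)CCCCC[C@@H](O[Si](C)(C)C(C)(C)C)c1cc(OCOC)c(Oc2cc(CCCCCC(O)C=C)cc(OCOC)c2)c(OCOC)c1 | intermediate (not isolated)
22 | 22-membered macrolactone of 20: ring made of the ester C(=O)–O, the vinyl-bearing carbinol carbon, five CH2, ring A (meta), the ether oxygen, ring B (para), the (R)-CH(OTBS) carbon and five CH2; both configurations at the vinyl-bearing carbon | C=CC1CCCCCc2cc(OCOC)cc(c2)Oc2c(OCOC)cc(cc2OCOC)[C@H](O[Si](C)(C)C(C)(C)C)CCCCCC(=O)O1 | intermediate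
23 | O-trimethylsilyl ketene acetal of 22 | C=CC1CCCCCc2cc(OCOC)cc(c2)Oc2c(OCOC)cc(cc2OCOC)[C@H](O[Si](C)(C)C(C)(C)C)CCCCC=C(O[Si](C)(C)C)O1 | intermediate (not isolated)
24 | trimethylsilyl ester of 25 | C[Si](C)(C)OC(=O)C1C/C=C/CCCCCc2cc(OCOC)cc(c2)Oc2c(OCOC)cc(cc2OCOC)[C@H](O[Si](C)(C)C(C)(C)C)CCCC1 | intermediate (not isolated)
25 | macrocyclic acid: O-TBS tris-O-MOM derivative of the target bearing a carboxyl group on the ring carbon next to the allylic CH2 on the carbinol side; E-alkene; R at the silyloxy carbon; both configurations at the carboxyl-bearing carbon | OC(=O)C1C/C=C/CCCCCc2cc(OCOC)cc(c2)Oc2c(OCOC)cc(cc2OCOC)[C@H](O[Si](C)(C)C(C)(C)C)CCCC1 | intermediate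
26 | 2-thioxopyridin-1(2H)-yl ester (thiohydroxamate ester) of 25 | S=c1ccccn1OC(=O)C1C/C=C/CCCCCc2cc(OCOC)cc(c2)Oc2c(OCOC)cc(cc2OCOC)[C@H](O[Si](C)(C)C(C)(C)C)CCCC1 | intermediate (not isolated)
27 | O-tert-butyldimethylsilyl tris-O-(methoxymethyl) derivative of the target (R; E) | COCOc1cc2cc(c1)Oc1c(OCOC)cc(cc1OCOC)[C@H](O[Si](C)(C)C(C)(C)C)CCCCCC/C=C/CCCCC2 | intermediate
28 | target | Oc1cc2cc(c1)Oc1c(O)cc(cc1O)[C@H](O)CCCCCC/C=C/CCCCC2 | target

**Step count and risks**

Total steps: 16. Longest linear sequence: 14 steps (steps 1–3 and 6–16, from 1 to 28).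

Steps most likely to fail:

1. Step 14. Enolisation or silylation of the macrolactone may be incomplete, the lactone enolate may fragment to a ketene before it is silylated, or a boat transition state may erode the E-selectivity. Fallback, from 19 back to 25: the vinyl carbinol of 19 is converted with allylic transposition (SOCl2, Et2O, −20 °C) into the primary (E)-allylic chloride F1. Slow addition of F1 to KN(SiMe3)2 in THF at high dilution (−78 → 0 °C) should close the same C–C bond by intramolecular C-alkylation of the ester enolate, giving the macrocyclic ethyl ester F2. Saponification (LiOH, THF/MeOH/H2O, 50 °C) then gives 25.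

2. Step 7. Alkyl transfer may be sluggish, or facial selectivity poor because the MOM oxygens compete for titanium. Fallback, from 10 back to 13: 12 is added to 10 with an achiral promoter (2-(dimethylamino)ethanol, toluene, 0 °C) to give the racemic hydroxy ester F3. Dess–Martin oxidation gives the keto ester F4. Asymmetric transfer hydrogenation with RuCl[(R,R)-TsDPEN](p-cymene) and HCO2H/Et3N, which reduces aryl ketones but not esters or aryl bromides, should then deliver 13.

3. Step 16. Acid may ionise the benzylic carbinol (racemisation, methyl ether formation, transannular arylation), or liberated formaldehyde equivalents may attack the electron-rich rings. Fallback, from 27 back to 28: the three MOM groups are removed first under aprotic Lewis-acid thiolysis (ZnBr2, n-PrSH, CH2Cl2, 0 °C) while the carbinol stays silylated, giving the mono-silyl ether triphenol F5. Buffered fluoride (Bu4NF, AcOH, THF, rt) then gives 28.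

**Further compounds**

F1 | step 14 | ethyl (7R)-7-[(tert-butyldimethylsilyl)oxy]-7-{4-[3-((6E)-8-chlorooct-6-en-1-yl)-5-(methoxymethoxy)phenoxy]-3,5-bis(methoxymethoxy)phenyl}heptanoate | CCOC(=O)CCCCC[C@@H](O[Si](C)(C)C(C)(C)C)c1cc(OCOC)c(Oc2cc(CCCCC/C=C/CCl)cc(OCOC)c2)c(OCOC)c1
F2 | step 14 | ethyl ester of macrocyclic acid 25 | CCOC(=O)C1C/C=C/CCCCCc2cc(OCOC)cc(c2)Oc2c(OCOC)cc(cc2OCOC)[C@H](O[Si](C)(C)C(C)(C)C)CCCC1
F3 | step 7 | racemic ethyl 7-{4-[3-bromo-5-(methoxymethoxy)phenoxy]-3,5-bis(methoxymethoxy)phenyl}-7-hydroxyheptanoate | CCOC(=O)CCCCCC(O)c1cc(OCOC)c(Oc2cc(Br)cc(OCOC)c2)c(OCOC)c1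
F4 | step 7 | ethyl 7-{4-[3-bromo-5-(methoxymethoxy)phenoxy]-3,5-bis(methoxymethoxy)phenyl}-7-oxoheptanoate | CCOC(=O)CCCCCC(=O)c1cc(OCOC)c(Oc2cc(Br)cc(OCOC)c2)c(OCOC)c1
F5 | step 16 | O-tert-butyldimethylsilyl derivative of the target (silyl ether at the benzylic carbinol; three free phenols) | Oc1cc2cc(c1)Oc1c(O)cc(cc1O)[C@H](O[Si](C)(C)C(C)(C)C)CCCCCC/C=C/CCCCC2
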